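**Strategy.** The lactone (O1, C2=O, C3, C4, C5; C7 is the carbinol carbon) is cut at C3–C4. This bond links two adjacent stereocentres, C3 next to the carbonyl carbon C2 and C4 bearing C5; with C5 disguised as an alkene carbon that is the pattern left by an ester-enolate Claisen rearrangement. One Ireland–Claisen step therefore forges C3–C4 and sets both centres through a single chair, steered by an (R)-allylic carbon, an E alkene and a Z ketene acetal, while C7 is carried in. The precursor is the (R,E)-5-arylpent-3-en-2-yl ester of an (S)-3-aryl-3-silyloxypropanoic acid, both phenols silylated. Ozonolysis, reduction and lactonisation, then fluoride, finish the synthesis.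

Key step: step 8

Remark: by CIP analysis the target is the (3S,4R,7S) trans lactone, and the (R)-allylic ester, E alkene and Z ketene acetal map onto exactly this; it is assumed that (R)-but-3-en-2-ol is bought enantiopure. Notation: TBS = tert-butyldimethylsilyl, Ar = 4-(TBS-oxy)-3-methoxyphenyl.

**Step 1**
Reactants: 1 acetovanillone; 2 dimethyl carbonate
Product: 3 methyl 3-(4-hydroxy-3-methoxyphenyl)-3-oxopropanoate
Conditions: NaH (3.5 equiv), THF, reflux; AcOH/H2O quench, 0 °C
Reagents that add atoms: none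
Why: Crossed Claisen condensation, in which the phenoxide forms first, the methyl ketone enolate is C-acylated by the carbonate, and deprotonation of the β-keto ester by the third equivalent of hydride pulls the equilibrium over.

**Step 2**
Reactants: 3 methyl 3-(4-hydroxy-3-methoxyphenyl)-3-oxopropanoate
Product: 4 methyl 3-Ar-3-oxopropanoate
Conditions: TBSCl, imidazole, CH2Cl2, 0 °C → rt
Reagents that add atoms: TBSCl, CC(C)(C)[Si](C)(C)Cl
Why: Imidazole-mediated O-silylation of the acidic phenol, which leaves the β-keto ester alone and blocks quinone-methide chemistry at the later benzylic alcohol.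

**Step 3**
Reactants: 5 eugenol
Product: 6 O-TBS eugenol (4-allyl-2-methoxyphenyl TBS ether)
Conditions: TBSCl, imidazole, DMF, rt
Reagents that add atoms: TBSCl, CC(C)(C)[Si](C)(C)Cl
Why: Imidazole-mediated O-silylation of the phenol, to which the terminal alkene is inert.

**Step 4**
Reactants: 6 O-TBS eugenol (2.5 equiv); 7 (R)-but-3-en-2-ol
Product: 8 (2R,3E)-5-Ar-pent-3-en-2-ol
Conditions: second-generation Grubbs catalyst RuCl2(=CHPh)(PCy3)(H2IMes) (3 mol%), 1,4-benzoquinone (10 mol%), CH2Cl2, 40 °C
Reagents that add atoms: none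
Why: Olefin cross-metathesis between a fast-dimerising allylarene (in excess) and a slower secondary allylic alcohol, which should favour the cross product and, by secondary metathesis, the E alkene; the carbinol centre of 7 is not touched, and benzoquinone intercepts ruthenium hydrides that would shift the double bond.

**Step 5**
Reactants: 4 methyl 3-Ar-3-oxopropanoate; 8 (2R,3E)-5-Ar-pent-3-en-2-ol
Product: 9 (2R,3E)-5-Ar-pent-3-en-2-yl 3-Ar-3-oxopropanoate
Conditions: DMAP (0.3 equiv), 4 Å MS, toluene, reflux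
Reagents that add atoms: none
Why: DMAP-catalysed transesterification of a β-keto ester (acyl-ketene pathway) driven by trapping methanol on sieves; only the acyl C–O bond is exchanged, so the (R)-carbinol of 8 is retained.

**Step 6**
Reactants: 9 (2R,3E)-5-Ar-pent-3-en-2-yl 3-Ar-3-oxopropanoate
Product: 10 (2R,3E)-5-Ar-pent-3-en-2-yl (3S)-3-Ar-3-hydroxypropanoate
Conditions: RuCl(p-cymene)[(S,S)-TsDPEN] (1 mol%), HCO2H/Et3N (5:2), CH2Cl2, 30 °C
Reagents that add atoms: none
Why: Noyori asymmetric transfer hydrogenation, in which Ru–H and N–H deliver hydride and proton to the aryl ketone in a six-membered transition state with the aryl group held against the cymene ligand, so the (S,S)-ligand should give the (S)-carbinol as it does with acetophenone while ester, alkene and silyl ethers are untouched.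

**Step 7**
Reactants: 10 (2R,3E)-5-Ar-pent-3-en-2-yl (3S)-3-Ar-3-hydroxypropanoate
Product: 11 (2R,3E)-5-Ar-pent-3-en-2-yl (3S)-3-Ar-3-(TBS-oxy)propanoate
Conditions: TBSCl (2.5 equiv), imidazole, DMF, rt
Reagents that add atoms: TBSCl, CC(C)(C)[Si](C)(C)Cl
Why: Imidazole-mediated silylation of the secondary benzylic alcohol (the excess also recaps any phenol bared in steps 5 and 6), which removes the chelating hydroxyl before enolisation.

**Step 8**
Reactants: 11 (2R,3E)-5-Ar-pent-3-en-2-yl (3S)-3-Ar-3-(TBS-oxy)propanoate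
Product: 14 (2S,3S,4E)-2-[(S)-Ar(TBS-oxy)methyl]-3-(Ar-methyl)hex-4-enoic acid, via Z trimethylsilyl ketene acetal 12 (not isolated), via trimethylsilyl ester 13 (not isolated)
Conditions: TMSCl/Et3N, THF/DMPU (55:45), −78 °C; LiN(iPr)2 added slowly (silylation in situ); −78 °C → rt, then 45 °C; 1 M HCl work-up
Reagents that add atoms: none
Why: Ireland–Claisen rearrangement: the amide base removes an α-proton through an open transition state in THF/DMPU and the enolate is silylated as it forms, so the Z ketene acetal 12 (C7 branch cis to OSiMe3) is made before silanolate can be expelled, and on warming 12 undergoes the suprafacial [3,3] shift through a chair to silyl ester 13, which the acid work-up hydrolyses to 14. The closest known reaction type is the chirality-transferring Ireland–Claisen rearrangement of secondary (E)-allylic esters. No ring is closed; the single new skeletal bond is C3–C4. C4 is controlled by the (R)-allylic carbon, whose methyl group takes the equatorial site so that the new bond enters the alkene face from which the ester oxygen departs, giving 4S and the E-propenyl group. C3 is controlled by the ketene acetal geometry, since in the same chair the C7 branch is equatorial like the arylmethyl group of the E alkene, giving 3S and hence the 3,4-relationship of the trans lactone. The step needs Z-enolate selectivity and chair-over-boat selectivity; DMPU should secure the first and the acyclic E alkene with equatorial methyl the second, while the C7 centre does not oppose them because in its A(1,3)-minimised rotamer (C7–H in plane) the aryl group lies on the face away from the forming bond and the silyl ether prevents a chelate that would favour the other face.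

**Step 9**
Reactants: 14 (2S,3S,4E)-2-[(S)-Ar(TBS-oxy)methyl]-3-(Ar-methyl)hex-4-enoic acid
Product: 17 (3S,4R)-3-[(S)-Ar(TBS-oxy)methyl]-4-(Ar-methyl)oxolan-2-one, via aldehyde acid 15 (not isolated), via hydroxy acid 16 (not isolated)
Conditions: O3, CH2Cl2/MeOH (4:1), −78 °C (Sudan Red 7B end point); NaBH4, −78 → 0 °C; aq. citric acid; PPTS (cat.), CH2Cl2, rt
Reagents that add atoms: ozone, O=[O+][O-]
Why: Ozonolysis with borohydride work-up should cut the propenyl group to the C5 alcohol (the alkene reacts far faster than the silylated arenes, and immediate cold reduction prevents epimerisation of C4 next to the aldehyde), and the γ-hydroxy acid then closes by 5-exo-trig lactonisation without touching a stereocentre.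

**Step 10**
Reactants: 17 (3S,4R)-3-[(S)-Ar(TBS-oxy)methyl]-4-(Ar-methyl)oxolan-2-one
Product: 18 (3S,4R)-3-[(S)-hydroxy(4-hydroxy-3-methoxyphenyl)methyl]-4-[(4-hydroxy-3-methoxyphenyl)methyl]oxolan-2-one (CNP0288801.2)
Conditions: Bu4NF/AcOH (1:1, 5 equiv), THF, 0 °C → rt
Reagents that add atoms: none
Why: Fluoride-induced cleavage of the three Si–O bonds, buffered with acetic acid so that the phenols stay protonated and retro-aldol cleavage, E1cB dehydration and quinone-methide formation at C7 are not triggered; no stereocentre is involved.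

**Compound list**
1 | acetovanillone | CC(=O)c1ccc(O)c(OC)c1 | starting material
2 | dimethyl carbonate | COC(=O)OC | starting material
3 | methyl 3-(4-hydroxy-3-methoxyphenyl)-3-oxopropanoate | COC(=O)CC(=O)c1ccc(O)c(OC)c1 | intermediate
4 | methyl 3-[4-(TBS-oxy)-3-methoxyphenyl]-3-oxopropanoate | COC(=O)CC(=O)c1ccc(O[Si](C)(C)C(C)(C)C)c(OC)c1 | intermediate
5 | eugenol | C=CCc1ccc(O)c(OC)c1 | starting material
6 | O-TBS eugenol | C=CCc1ccc(O[Si](C)(C)C(C)(C)C)c(OC)c1 | intermediate
7 | (R)-but-3-en-2-ol | C[C@@H](O)C=C | starting material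
8 | (2R,3E)-5-[4-(TBS-oxy)-3-methoxyphenyl]pent-3-en-2-ol | COc1cc(C/C=C/[C@@H](C)O)ccc1O[Si](C)(C)C(C)(C)C | intermediate
9 | (2R,3E)-5-Ar-pent-3-en-2-yl 3-Ar-3-oxopropanoate | COc1cc(C/C=C/[C@@H](C)OC(=O)CC(=O)c2ccc(O[Si](C)(C)C(C)(C)C)c(OC)c2)ccc1O[Si](C)(C)C(C)(C)C | intermediate
10 | (2R,3E)-5-Ar-pent-3-en-2-yl (3S)-3-Ar-3-hydroxypropanoate | COc1cc(C/C=C/[C@@H](C)OC(=O)C[C@H](O)c2ccc(O[Si](C)(C)C(C)(C)C)c(OC)c2)ccc1O[Si](C)(C)C(C)(C)C | intermediate
11 | (2R,3E)-5-Ar-pent-3-en-2-yl (3S)-3-Ar-3-(TBS-oxy)propanoate (key-step precursor) | COc1cc(C/C=C/[C@@H](C)OC(=O)C[C@H](O[Si](C)(C)C(C)(C)C)c2ccc(O[Si](C)(C)C(C)(C)C)c(OC)c2)ccc1O[Si](C)(C)C(C)(C)C | intermediate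
12 | Z O-trimethylsilyl ketene acetal of 11 (C7 branch cis to OSiMe3) | COc1cc(C/C=C/[C@@H](C)O/C(O[Si](C)(C)C)=C/[C@H](O[Si](C)(C)C(C)(C)C)c2ccc(O[Si](C)(C)C(C)(C)C)c(OC)c2)ccc1O[Si](C)(C)C(C)(C)C | intermediate
13 | trimethylsilyl ester of 14 | COc1cc(C[C@@H](/C=C/C)[C@H](C(=O)O[Si](C)(C)C)[C@H](O[Si](C)(C)C(C)(C)C)c2ccc(O[Si](C)(C)C(C)(C)C)c(OC)c2)ccc1O[Si](C)(C)C(C)(C)C | intermediate
14 | (2S,3S,4E)-2-[(S)-Ar(TBS-oxy)methyl]-3-(Ar-methyl)hex-4-enoic acid (key-step product) | COc1cc(C[C@@H](/C=C/C)[C@H](C(=O)O)[C@H](O[Si](C)(C)C(C)(C)C)c2ccc(O[Si](C)(C)C(C)(C)C)c(OC)c2)ccc1O[Si](C)(C)C(C)(C)C | intermediate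
15 | (2S,3R)-2-[(S)-Ar(TBS-oxy)methyl]-3-(Ar-methyl)-4-oxobutanoic acid | COc1cc(C[C@@H](C=O)[C@H](C(=O)O)[C@H](O[Si](C)(C)C(C)(C)C)c2ccc(O[Si](C)(C)C(C)(C)C)c(OC)c2)ccc1O[Si](C)(C)C(C)(C)C | intermediate
16 | (2S,3R)-2-[(S)-Ar(TBS-oxy)methyl]-3-(Ar-methyl)-4-hydroxybutanoic acid | COc1cc(C[C@@H](CO)[C@H](C(=O)O)[C@H](O[Si](C)(C)C(C)(C)C)c2ccc(O[Si](C)(C)C(C)(C)C)c(OC)c2)ccc1O[Si](C)(C)C(C)(C)C | intermediate
17 | (3S,4R)-3-[(S)-Ar(TBS-oxy)methyl]-4-(Ar-methyl)oxolan-2-one | COc1cc(C[C@H]2COC(=O)[C@@H]2[C@H](O[Si](C)(C)C(C)(C)C)c2ccc(O[Si](C)(C)C(C)(C)C)c(OC)c2)ccc1O[Si](C)(C)C(C)(C)C | intermediate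
18 | (3S,4R)-3-[(S)-hydroxy(4-hydroxy-3-methoxyphenyl)methyl]-4-[(4-hydroxy-3-methoxyphenyl)methyl]oxolan-2-one | COc1cc(C[C@H]2COC(=O)[C@@H]2[C@H](O)c2ccc(O)c(OC)c2)ccc1O | target

**Step count.** Total: 10 steps. Longest linear sequence: 8 steps (1, 2, 5, 6, 7, 8, 9, 10 from acetovanillone; the eugenol branch through steps 3 and 4 is equally long).

**Steps most likely to fail**

Step 8. The lithium enolate may expel silanolate (E1cB, giving the cinnamate ester) before it is silylated, or the enolate geometry may leak so that the C3-epimeric series forms. The fallback leaves ester-enolate chemistry, sets out from 8 and returns at 18. Johnson–Claisen rearrangement of 8 with triethyl orthoacetate and catalytic propionic acid at 140 °C should give ethyl (3R,4E)-3-(Ar-methyl)hex-4-enoate F1 with the same equatorial-methyl chirality transfer. Ozonolysis with NaBH4 work-up and acid-induced lactonisation should give (4R)-4-(Ar-methyl)oxolan-2-one F2. Its lithium enolate (LiN(iPr)2, THF, −78 °C) should add to 4-(TBS-oxy)-3-methoxybenzaldehyde F3 (from vanillin, TBSCl, imidazole) anti to the C4 substituent, giving the 3,4-trans aldol adduct F4 as a mixture of C7 epimers. Dess–Martin periodinane should converge both epimers to the keto lactone (3S,4R)-3-(Ar-carbonyl)-4-(Ar-methyl)oxolan-2-one F5. Chelation-controlled reduction with Zn(BH4)2 in Et2O at −20 °C (hydride anti to C4 in the zinc chelate) should then give the (7S)-hydroxy lactone (3S,4R)-3-[(S)-Ar(hydroxy)methyl]-4-(Ar-methyl)oxolan-2-one F6. Buffered fluoride as in step 10 converts F6 into 18.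

Step 4. Ruthenium hydride species may move the allylarene double bond into conjugation, and E selectivity may be incomplete, which would feed the wrong alkene geometry into the key step. The fallback avoids metathesis and sets the carbinol by reagent control; it sets out from 6 and returns at 8. Ozonolysis of 6 (CH2Cl2, −78 °C, PPh3 work-up) should give (4-(TBS-oxy)-3-methoxyphenyl)acetaldehyde F7. Wittig reaction with the stabilised ylide Ph3P=CHC(O)CH3 in CH2Cl2 should give (3E)-5-Ar-pent-3-en-2-one F8. Corey–Bakshi–Shibata reduction with the (S)-methyl oxazaborolidine and catecholborane in toluene at −78 °C, with the alkenyl group acting as the large substituent, should give the (R)-alcohol 8.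

Step 10. Once a phenol is freed under basic fluoride, the phenoxide may push out the benzylic oxygen (quinone methide), or the β-hydroxy lactone may undergo retro-aldol cleavage or dehydration, scrambling C7 and C3. The fallback unmasks in two stages under non-basic conditions; it sets out from 17 and returns at 18. KHF2 in MeOH at rt should remove only the two aryl silyl ethers, giving (3S,4R)-3-[(S)-(4-hydroxy-3-methoxyphenyl)(TBS-oxy)methyl]-4-[(4-hydroxy-3-methoxyphenyl)methyl]oxolan-2-one F9. HF·pyridine buffered with pyridine in THF at 0 °C should then cleave the benzylic silyl ether to give 18.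

**Further compounds**
F1 | step 8 | ethyl (3R,4E)-3-[[4-(TBS-oxy)-3-methoxyphenyl]methyl]hex-4-enoate | COc1cc(C[C@@H](/C=C/C)CC(=O)OCC)ccc1O[Si](C)(C)C(C)(C)C
F2 | step 8 | (4R)-4-[[4-(TBS-oxy)-3-methoxyphenyl]methyl]oxolan-2-one | COc1cc(C[C@H]2COC(=O)C2)ccc1O[Si](C)(C)C(C)(C)C
F3 | step 8 | 4-(TBS-oxy)-3-methoxybenzaldehyde | COc1cc(C=O)ccc1O[Si](C)(C)C(C)(C)C
F4 | step 8 | (3S,4R)-3-[Ar(hydroxy)methyl]-4-(Ar-methyl)oxolan-2-one, mixture of C7 epimers | COc1cc(C[C@H]2COC(=O)[C@@H]2C(O)c2ccc(O[Si](C)(C)C(C)(C)C)c(OC)c2)ccc1O[Si](C)(C)C(C)(C)C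
F5 | step 8 | (3S,4R)-3-(Ar-carbonyl)-4-(Ar-methyl)oxolan-2-one | COc1cc(C[C@H]2COC(=O)[C@@H]2C(=O)c2ccc(O[Si](C)(C)C(C)(C)C)c(OC)c2)ccc1O[Si](C)(C)C(C)(C)C
F6 | step 8 | (3S,4R)-3-[(S)-Ar(hydroxy)methyl]-4-(Ar-methyl)oxolan-2-one | COc1cc(C[C@H]2COC(=O)[C@@H]2[C@H](O)c2ccc(O[Si](C)(C)C(C)(C)C)c(OC)c2)ccc1O[Si](C)(C)C(C)(C)C
F7 | step 4 | [4-(TBS-oxy)-3-methoxyphenyl]acetaldehyde | COc1cc(CC=O)ccc1O[Si](C)(C)C(C)(C)C
F8 | step 4 | (3E)-5-[4-(TBS-oxy)-3-methoxyphenyl]pent-3-en-2-one | COc1cc(C/C=C/C(C)=O)ccc1O[Si](C)(C)C(C)(C)C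
F9 | step 10 | (3S,4R)-3-[(S)-(4-hydroxy-3-methoxyphenyl)(TBS-oxy)methyl]-4-[(4-hydroxy-3-methoxyphenyl)methyl]oxolan-2-one | COc1cc(C[C@H]2COC(=O)[C@@H]2[C@H](O[Si](C)(C)C(C)(C)C)c2ccc(O)c(OC)c2)ccc1O
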